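## Structural features

β-Collatolic acid (27) consists of two benzenoid rings joined by a single diaryl ether oxygen. Ring A is the benzo ring of a 6-methoxy-3-pentylisocoumarin (lactone carbonyl C1 on C8a, C4 on C4a, ether oxygen on C8). Ring B is a pentasubstituted benzoic acid (C1' CO2H, C2' OH, C4' OH, C5' O-aryl, C6' CH2COC5H11). There is no stereocentre, so the difficulties are regiochemical and steric. The ether oxygen lies between C8a on ring A and C4'–O and C6'–CH2 on ring B, so it is a tri-ortho-substituted ether between two electron-rich rings. Both rings carry the same carboxyl-plus-2-oxoheptyl motif, closed to an enol lactone on ring A and open on ring B, so the two arms must be kept distinguishable throughout. Fragile points are the 2,4-dihydroxybenzoic acid of ring B (decarboxylation in hot acid), its keto acid (can dehydrate to a second enol lactone), the ring A lactone (opened by hydroxide) and the single methyl ether, which must survive unmasking of the ring B phenols. The key step uses the vicinal pair C8a/C4a of ring A: they carry C1 and C4, and C8a is next to the oxygen-bearing C8. This is the pattern formed when an aryne polarised by a neighbouring oxygen inserts into the C–C bond of a malonate.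

## Logic of the disconnections

27 ⇒ 26. The two O–benzyl bonds, the O–tert-butyl bond and the two ketal C–O bonds of ring B are the last bonds to be broken in the forward sense. The free phenols and the keto acid of ring B are the most fragile part and are released together at the end. This keeps every reactive group of ring B inert through the route. The forward step must spare the methyl ether and lactone of ring A and must not dehydrate the liberated keto acid.

26 ⇒ 25. The lactone C1–O2 bond is cut. The enol lactone is closed by dehydration of a keto acid under non-acidic conditions, at a point where the corresponding arm of ring B is blocked twice (tert-butyl ester and ketal). This reduces the heterocycle to an open-chain keto acid. The forward step must activate the carboxyl group without acid.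

25 ⇒ 22 + 4 (through 23 and 24). The C4–C3 bond is cut, and one carboxyl carbon is lost as CO2 in the forward direction. The CH2 group of 22 is doubly activated and takes the acyl group of 4; water then opens the anhydride and 24 decarboxylates. 22 ⇐ 21 ⇐ 20 are functional-group changes only. The ring A arm is thus drawn from the same C6 source as the ring B arm. The forward steps need C- rather than O-acylation and a ring B ester that resists hydroxide, hence tert-butyl.

20 ⇒ 17 + 18 (through 19). The bonds C4a–C4 and C8a–C1 are cut. Both carbon substituents of ring A come from 18 in one operation. The gain is a ring A precursor with only heteroatom substituents. The forward step needs the nucleophile to enter at C4a and the charge to develop at C8a, and needs ring B to carry no acidic or electrophilic group.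

17 ⇒ 14 (through 15 and 16). The C–Si and O–S bonds are cut. Silicon is delivered from the phenol oxygen to the carbon that carried bromine, and the freed oxygen is sulfonylated in the same flask. The demand is that halogen–metal exchange outruns any attack on ring B.

14 ⇒ 13 ⇒ 10 + 12, and 12 ⇒ 11. The diaryl ether C8–O bond is cut, which splits the molecule into two halves of similar size. The phenol oxygen of the ring A half is carried as an allyl ether, because a free ortho-bromophenoxide would be a deactivated electrophile and a competing nucleophile. Silicon and triflate are introduced only after the coupling, because a silyl triflate would not survive the basic copper conditions. 11 is symmetric, so either bromide serves. The demand is a single substitution on 12 with a crowded phenol.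

10 ⇒ 9 ⇒ 8 ⇒ 7. The C5'–O bond (phenol from bromide) and the ester alkyl–oxygen bonds are cut. The ester is exchanged after the ketal is in place, because ketalisation is safer on a methyl ester. The demand is hydroxylation of a di-ortho-substituted bromide without loss of the tert-butyl ester.

7 ⇒ 6 ⇒ 3 + 5, and 5 ⇐ 4. The ketal is removed and the C6'-CH2–C(=O) bond is cut. The benzylic methyl group next to the ester is the natural nucleophile and 5 is an acyl donor that stops at the ketone. The demand is benzylic deprotonation without touching the aryl bromide.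

3 ⇒ 2 ⇒ 1. The C5'–Br bond and the two O–benzyl bonds are cut. This leads to a commercial ester that already holds the carboxyl carbon, the methyl group and both oxygens of ring B. The demand is bromination at C5' rather than at C3'.

## Other disconnections considered

Alternative 1: The cut lies inside ring A, at C8a–C4a and C7–C8, so that ring A comes from 18 and the acyclic enone A2. In the forward direction, conjugate addition of the malonate to A2 and Claisen-type closure of the methyl ketone enolate onto one ester would give the cyclohexane-1,3-dione A1. Its two stereocentres are lost on aromatisation. The C6 oxygen would then be methylated, the C8 oxygen position joined to the ring B phenol 10 by addition–elimination on an activated enol derivative, and the ring dehydrogenated.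

- In its favour: the annulation is classical base-mediated chemistry with no regiochemical ambiguity and no transition metal, fluoride or silyl triflate. A phenoxide adding to an activated enone carbon is also a gentler route to a crowded aryl ether than a copper coupling of two arenes. On these points it equals or betters the chosen plan.
- Against it here: the two oxygens of A1 must be differentiated, with ring B going onto the more hindered one next to the ester-bearing carbon. An oxidation is needed for aromatisation in the presence of the electron-rich ring B. Most seriously, ring A would then carry the same ketal-masked oxoheptyl arm beside an ester as ring B, so closing one and leaving the other open needs a second, orthogonal mask.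
- Comparison: the chosen plan makes the ring A arm in a different oxidation state (a homophthalate) and so differentiates the rings by construction. Mechanistically this is thermodynamically controlled enolate chemistry against a kinetically controlled aryne cascade. The step count is comparable, since A2 itself needs several steps, but the linear sequence is longer because ring A is built along the main line.

Alternative 2: The cut removes both carbon substituents of ring B, at C1'–carbonyl and C6'–CH2. In the forward direction the diaryl ether A5 would be acylated at C1' by the acid chloride A4 under AlCl3 (or P2O5 in methanesulfonic acid), and the aryl vinyl ketone would undergo Nazarov closure onto C6' to give the indanone A3. Hydroxylation at C2 of the indanone and cleavage of the C1–C2 bond would then release the carboxylic acid and the 2-oxoheptyl arm together.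

- In its favour: the ether bond of A5 is made while ring B has no carbon substituents, so the coupling is far less crowded; this is better than the chosen plan. Acid and ketone emerge at the right oxidation level from one cleavage, with no ester or ketal on ring B; this is better in protecting-group economy.
- Against it here: a strong Lewis acid meets isopropyl ethers that become chelated to the new ketone, and an enol lactone. Acylation at C3' or on ring A may compete. The Nazarov closure must occur at C6', which is meta to both alkoxy groups and shielded by the aryloxy group, from a ketone deactivated by ortho and para oxygen donation. The oxidative cleavage must spare the C3=C4 bond of the isocoumarin.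
- Comparison: the cationic cascade under harsh acid is less predictable than the fluoride-triggered insertion at room temperature. It could be shorter on ring B, but A5 still needs its isocoumarin built first, so the effort is shifted rather than saved and the route is more linear.

Alternative 3: The cut is a [4+2] disconnection of ring B at C1'–C2' and C5'–C6'. In the forward direction the bis(silyloxy)diene A7, carried on the isocoumarin oxygen, would add to the alkynoate A8; loss of methanol and desilylation would give the fully substituted benzoate A6.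

- In its favour: ring B is formed with all six positions defined and the phenols already free. The ether oxygen is attached earlier by alkylation at sp3 carbon, so there is no hindered aryl–oxygen coupling; this is better than the chosen plan. The end game (hydrogenolysis of a benzyl ester, mild ketal hydrolysis) is at least as gentle.
- Against it here: dienes of this kind react readily only with strongly activated dienophiles, and A8 is mono-activated and β-branched. The heat then needed endangers the silyl enol ethers. The diene terminus carries a bulky aryloxy group exactly where bonding to the hindered alkyne carbon must occur. Making A7 needs strong base in the presence of the lactone.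
- Comparison: regiocontrol by diene polarisation is of similar quality to aryne polarisation in the chosen plan. The finished isocoumarin, the most valuable intermediate, would be committed to the least reliable step, whereas the chosen plan joins two separately made halves in mid-route and relies on a well-precedented insertion.

Key step: step 13

Assumption: 27 is treated as the open-chain keto acid as drawn; a lactol formed reversibly between the ring B carboxyl group and the side-chain ketone counts as the same compound.

## Route

Step 1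
Reactants: 1 methyl 2,4-dihydroxy-6-methylbenzoate (methyl orsellinate)
Product: 2 methyl 2,4-bis(benzyloxy)-6-methylbenzoate
Conditions: BnBr, K2CO3, DMF, 60 °C
Reagents that add atoms: benzyl bromide, BrCc1ccccc1
Why: Williamson ether synthesis; carbonate in DMF alkylates both phenols, the hydrogen-bonded 2-OH more slowly, hence excess halide and warming; benzyl ethers are chosen because they can later be removed either by Lewis acid at −78 °C or by hydrogenolysis.

Step 2
Reactants: 2 methyl 2,4-bis(benzyloxy)-6-methylbenzoate
Product: 3 methyl 4,6-bis(benzyloxy)-3-bromo-2-methylbenzoate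
Conditions: NBS, MeCN, 0 °C → rt
Reagents that add atoms: N-bromosuccinimide, O=C1CCC(=O)N1Br
Why: Electrophilic aromatic bromination; the position para to one ether and ortho to the other (next to the methyl group) is attacked in preference to the position flanked by both benzyloxy groups, as is usual for resorcinol diethers.

Step 3
Reactants: 4 hexanoyl chloride
Product: 5 N-methoxy-N-methylhexanamide
Conditions: MeNHOMe·HCl, Et3N, CH2Cl2, 0 °C → rt
Reagents that add atoms: N,O-dimethylhydroxylamine hydrochloride, CNOC.Cl
Why: Acylation of an amine by an acid chloride; it turns the C6 source into an acyl donor that stops at the ketone stage.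

Step 4
Reactants: 3 methyl 4,6-bis(benzyloxy)-3-bromo-2-methylbenzoate; 5 N-methoxy-N-methylhexanamide
Product: 6 methyl 4,6-bis(benzyloxy)-3-bromo-2-(2-oxoheptyl)benzoate
Conditions: LiN(iPr)2, THF, −78 °C; then 5, −78 → −40 °C; aq. NH4Cl
Reagents that add atoms: none
Why: Lateral lithiation of an ortho-toluate followed by Weinreb ketone synthesis; the chelated tetrahedral adduct prevents over-addition and keeps the acidic benzyl ketone from quenching the anion, and the amide base does not exchange the aryl bromide.

Step 5
Reactants: 6 methyl 4,6-bis(benzyloxy)-3-bromo-2-(2-oxoheptyl)benzoate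
Product: 7 methyl 4,6-bis(benzyloxy)-3-bromo-2-[(2-pentyl-1,3-dioxolan-2-yl)methyl]benzoate
Conditions: Me3SiOCH2CH2OSiMe3, TMSOTf (cat.), CH2Cl2, −78 → −20 °C; pyridine quench
Reagents that add atoms: 1,2-bis(trimethylsilyloxy)ethane, C[Si](C)(C)OCCO[Si](C)(C)C
Why: Aprotic ketalisation under silyl triflate catalysis, driven by formation of hexamethyldisiloxane; it is done on the methyl ester because a methyl ester cannot lose its alkyl group if its carbonyl oxygen attacks the activated ketone, whereas a tert-butyl ester could and would then go on to an isocoumarin.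

Step 6
Reactants: 7 methyl 4,6-bis(benzyloxy)-3-bromo-2-[(2-pentyl-1,3-dioxolan-2-yl)methyl]benzoate
Product: 8 4,6-bis(benzyloxy)-3-bromo-2-[(2-pentyl-1,3-dioxolan-2-yl)methyl]benzoic acid
Conditions: KOH, DMSO/H2O, 100 °C; then cold 1 M HCl to pH 4
Reagents that add atoms: potassium hydroxide, [K+].[OH-]
Why: Saponification of a di-ortho-substituted benzoate, which needs poorly solvated hydroxide and heat; ketal, benzyl ethers and the electron-rich aryl bromide are inert to base, and the brief cold acidification spares the ketal.

Step 7
Reactants: 8 4,6-bis(benzyloxy)-3-bromo-2-[(2-pentyl-1,3-dioxolan-2-yl)methyl]benzoic acid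
Product: 9 tert-butyl 4,6-bis(benzyloxy)-3-bromo-2-[(2-pentyl-1,3-dioxolan-2-yl)methyl]benzoate
Conditions: t-BuOC(=N-iPr)NH-iPr, CH2Cl2, rt → 40 °C
Reagents that add atoms: O-tert-butyl-N,N'-diisopropylisourea, CC(C)N=C(OC(C)(C)C)NC(C)C
Why: Esterification by O-alkylation of the carboxylate with the protonated isourea, so the crowded acyl carbon is not attacked and the ketal sees no strong acid; the tert-butyl ester is the one ester that will outlast the hydroxide used later on the two methyl esters of ring A.

Step 8
Reactants: 9 tert-butyl 4,6-bis(benzyloxy)-3-bromo-2-[(2-pentyl-1,3-dioxolan-2-yl)methyl]benzoate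
Product: 10 tert-butyl 4,6-bis(benzyloxy)-3-hydroxy-2-[(2-pentyl-1,3-dioxolan-2-yl)methyl]benzoate
Conditions: Pd2(dba)3 (cat.), t-BuXPhos (cat.), KOH, 1,4-dioxane/H2O, 100 °C; aq. NH4Cl
Reagents that add atoms: potassium hydroxide, [K+].[OH-]
Why: Palladium-catalysed hydroxylation of an aryl bromide (C–O cross-coupling with hydroxide); the bulky biaryl phosphine promotes reductive elimination from the hindered arylpalladium hydroxide, the two ortho substituents keep the product phenoxide from coupling again, and the tert-butyl ester resists hydroxide.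

Step 9
Reactants: 11 2,6-dibromo-4-methoxyphenol
Product: 12 1,3-dibromo-5-methoxy-2-(prop-2-en-1-yloxy)benzene
Conditions: allyl bromide, K2CO3, acetone, reflux
Reagents that add atoms: allyl bromide, C=CCBr
Why: Williamson ether synthesis; the phenol is capped because a free ortho-bromophenoxide is a poor electrophile and a competing nucleophile in copper coupling, and allyl is removable later without acid, base or hydrogen.

Step 10
Reactants: 10 tert-butyl 4,6-bis(benzyloxy)-3-hydroxy-2-[(2-pentyl-1,3-dioxolan-2-yl)methyl]benzoate; 12 1,3-dibromo-5-methoxy-2-(prop-2-en-1-yloxy)benzene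
Product: 13 tert-butyl 4,6-bis(benzyloxy)-3-[3-bromo-5-methoxy-2-(prop-2-en-1-yloxy)phenoxy]-2-[(2-pentyl-1,3-dioxolan-2-yl)methyl]benzoate
Conditions: CuI (cat.), picolinic acid (cat.), K3PO4, DMSO, 90 °C; 12 in excess
Reagents that add atoms: none
Why: Ullmann ether synthesis in its ligand-accelerated form (monovalent copper with a picolinate ligand), a system suited to 2,6-disubstituted phenols and ortho-substituted aryl halides; 12 is symmetric so either bromide gives the same product, and its excess together with the greater crowding and electron density of 13 should stop the reaction after one substitution.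

Step 11
Reactants: 13 tert-butyl 4,6-bis(benzyloxy)-3-[3-bromo-5-methoxy-2-(prop-2-en-1-yloxy)phenoxy]-2-[(2-pentyl-1,3-dioxolan-2-yl)methyl]benzoate
Product: 14 tert-butyl 4,6-bis(benzyloxy)-3-(3-bromo-2-hydroxy-5-methoxyphenoxy)-2-[(2-pentyl-1,3-dioxolan-2-yl)methyl]benzoate
Conditions: Pd(PPh3)4 (cat.), morpholine, THF, rt
Reagents that add atoms: none
Why: Tsuji–Trost deallylation; zerovalent palladium ionises the allyl aryl ether and morpholine traps the allyl fragment, while the hindered electron-rich aryl bromide should not undergo oxidative addition at room temperature.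

Step 12
Reactants: 14 tert-butyl 4,6-bis(benzyloxy)-3-(3-bromo-2-hydroxy-5-methoxyphenoxy)-2-[(2-pentyl-1,3-dioxolan-2-yl)methyl]benzoate
Product: 17 tert-butyl 4,6-bis(benzyloxy)-3-{5-methoxy-2-[(trifluoromethylsulfonyl)oxy]-3-(trimethylsilyl)phenoxy}-2-[(2-pentyl-1,3-dioxolan-2-yl)methyl]benzoate, via aryl trimethylsilyl ether 15 (not isolated), via lithium 2-silylphenoxide 16 (not isolated)
Conditions: (Me3Si)2NH, THF, 65 °C, evaporate; n-BuLi, THF, −78 °C; Tf2O, −78 → 0 °C
Reagents that add atoms: hexamethyldisilazane, C[Si](C)(C)N[Si](C)(C)C; trifluoromethanesulfonic anhydride, O=S(=O)(OS(=O)(=O)C(F)(F)F)C(F)(F)F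
Why: O-silylation, bromine–lithium exchange and retro-Brook rearrangement (1,3 shift of silicon from oxygen to carbon, driven by formation of the lithium phenoxide), then triflation of that phenoxide in the same flask; exchange at −78 °C should be much faster than addition to the shielded tert-butyl ester.

Step 13
Reactants: 17 tert-butyl 4,6-bis(benzyloxy)-3-{5-methoxy-2-[(trifluoromethylsulfonyl)oxy]-3-(trimethylsilyl)phenoxy}-2-[(2-pentyl-1,3-dioxolan-2-yl)methyl]benzoate; 18 dimethyl malonate
Product: 20 tert-butyl 4,6-bis(benzyloxy)-3-[5-methoxy-2-(methoxycarbonyl)-3-(2-methoxy-2-oxoethyl)phenoxy]-2-[(2-pentyl-1,3-dioxolan-2-yl)methyl]benzoate, via 3-aryloxy-5-methoxybenzyne 19 (not isolated)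
Conditions: KF, 18-crown-6, THF, rt; 18 in slight excess
Reagents that add atoms: none
Why: Fluoride attacks silicon and the resulting aryl anion expels triflate to give aryne 19. The potassium enolate of 18 adds to the aryne carbon remote from the aryloxy group (the future C4a), which places the aryl anion on the future C8a next to the ether oxygen. This anion adds to one ester carbonyl (4-exo-trig) to give a benzocyclobutenoxide, which fragments so that the former malonate C–C bond is replaced by C4a–C4 and C8a–C1. The closest known reaction type is the fluoride-induced insertion of arynes from 2-(trimethylsilyl)aryl triflates into the C–C bond of malonates and β-keto esters (acyl-alkylation of arynes). No ring remains in the product, the four-membered ring being only a transient, and no stereocentre is formed. The step needs regioselectivity: the inductively withdrawing C8 oxygen distorts the aryne so that the nucleophile enters meta to it and the charge develops ortho to it, the bulk of ring B reinforces this, and the 6-methoxy group, one position further away, has only a weak opposing effect. It also needs the aryl anion to reach the ester before it is protonated by 18, which is helped by a small excess of 18, slow aryne release at room temperature and the absence of any acidic or electrophilic group on ring B.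

Step 14
Reactants: 20 tert-butyl 4,6-bis(benzyloxy)-3-[5-methoxy-2-(methoxycarbonyl)-3-(2-methoxy-2-oxoethyl)phenoxy]-2-[(2-pentyl-1,3-dioxolan-2-yl)methyl]benzoate
Product: 21 2-{4,6-bis(benzyloxy)-3-(tert-butoxycarbonyl)-2-[(2-pentyl-1,3-dioxolan-2-yl)methyl]phenoxy}-6-(carboxymethyl)-4-methoxybenzoic acid
Conditions: KOH, EtOH/H2O, 80 °C; then cold 1 M HCl to pH 3
Reagents that add atoms: potassium hydroxide, [K+].[OH-]
Why: Saponification; the arylacetate reacts readily and the alkoxy-flanked benzoate on heating, as with 3,5-dialkoxyhomophthalates, while the tert-butyl ester is shielded from acyl attack and the ketal is inert to base.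

Step 15
Reactants: 21 2-{4,6-bis(benzyloxy)-3-(tert-butoxycarbonyl)-2-[(2-pentyl-1,3-dioxolan-2-yl)methyl]phenoxy}-6-(carboxymethyl)-4-methoxybenzoic acid
Product: 22 tert-butyl 4,6-bis(benzyloxy)-3-[(6-methoxy-1,3-dioxo-3,4-dihydro-1H-isochromen-8-yl)oxy]-2-[(2-pentyl-1,3-dioxolan-2-yl)methyl]benzoate
Conditions: Ac2O, toluene, 80 °C
Reagents that add atoms: none
Why: Cyclodehydration of a homophthalic acid through the mixed anhydride of the arylacetic acid to the six-membered cyclic anhydride; neutral conditions spare the ketal and the tert-butyl ester.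

Step 16
Reactants: 22 tert-butyl 4,6-bis(benzyloxy)-3-[(6-methoxy-1,3-dioxo-3,4-dihydro-1H-isochromen-8-yl)oxy]-2-[(2-pentyl-1,3-dioxolan-2-yl)methyl]benzoate; 4 hexanoyl chloride
Product: 25 2-{4,6-bis(benzyloxy)-3-(tert-butoxycarbonyl)-2-[(2-pentyl-1,3-dioxolan-2-yl)methyl]phenoxy}-4-methoxy-6-(2-oxoheptyl)benzoic acid, via 4-hexanoyl anhydride 23 (not isolated), via β-keto diacid 24 (not isolated)
Conditions: Me2NC(=NH)NMe2, Et3N, MeCN, 0 °C; then H2O, 40 °C; 1 M HCl to pH 3
Reagents that add atoms: water, O
Why: C-acylation of the enolate of a homophthalic anhydride by an acid chloride (a Dakin–West-type acylation), then hydrolysis of the anhydride to a 2-aryl-3-oxo acid that loses CO2 through the usual cyclic transition state; hydrolysing under mild conditions rather than heating in strong acid keeps the tert-butyl ester and the ketal of ring B.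

Step 17
Reactants: 25 2-{4,6-bis(benzyloxy)-3-(tert-butoxycarbonyl)-2-[(2-pentyl-1,3-dioxolan-2-yl)methyl]phenoxy}-4-methoxy-6-(2-oxoheptyl)benzoic acid
Product: 26 tert-butyl 4,6-bis(benzyloxy)-3-[(6-methoxy-1-oxo-3-pentyl-1H-isochromen-8-yl)oxy]-2-[(2-pentyl-1,3-dioxolan-2-yl)methyl]benzoate
Conditions: Ac2O, Et3N, toluene, 60 °C
Reagents that add atoms: none
Why: Enol lactonisation of a 2-(2-oxoalkyl)benzoic acid through its mixed anhydride (6-exo-trig attack of the enol oxygen), the classical isocoumarin closure run without acid; only ring A can close because the matching arm of ring B is still a tert-butyl ester and a ketal.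

Step 18
Reactants: 26 tert-butyl 4,6-bis(benzyloxy)-3-[(6-methoxy-1-oxo-3-pentyl-1H-isochromen-8-yl)oxy]-2-[(2-pentyl-1,3-dioxolan-2-yl)methyl]benzoate
Product: 27 β-collatolic acid, 2,4-dihydroxy-5-[(6-methoxy-1-oxo-3-pentyl-1H-isochromen-8-yl)oxy]-6-(2-oxoheptyl)benzoic acid
Conditions: BCl3, C6HMe5, CH2Cl2, −78 → 0 °C; then 1 M HCl, THF, rt
Reagents that add atoms: water, O
Why: Lewis-acid debenzylation with a cation scavenger; BCl3 ionises the benzyl ethers already at −78 °C and pentamethylbenzene traps the benzyl cations so that the electron-rich rings are not benzylated, the tert-butyl ester and dioxolane are cleaved on warming, and dilute aqueous acid completes hydrolysis to the ketone; the methyl ether (no flanking carbonyl) and the lactone should not react below 0 °C.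

## Compound list

1 | methyl 2,4-dihydroxy-6-methylbenzoate (methyl orsellinate) | COC(=O)c1c(C)cc(O)cc1O | starting material
2 | methyl 2,4-bis(benzyloxy)-6-methylbenzoate | COC(=O)c1c(C)cc(OCc2ccccc2)cc1OCc3ccccc3 | intermediate
3 | methyl 4,6-bis(benzyloxy)-3-bromo-2-methylbenzoate | COC(=O)c1c(C)c(Br)c(OCc2ccccc2)cc1OCc3ccccc3 | intermediate
4 | hexanoyl chloride | CCCCCC(Cl)=O | starting material
5 | N-methoxy-N-methylhexanamide | CCCCCC(=O)N(C)OC | intermediate
6 | methyl 4,6-bis(benzyloxy)-3-bromo-2-(2-oxoheptyl)benzoate | CCCCCC(=O)Cc1c(Br)c(OCc2ccccc2)cc(OCc3ccccc3)c1C(=O)OC | intermediate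
7 | methyl 4,6-bis(benzyloxy)-3-bromo-2-[(2-pentyl-1,3-dioxolan-2-yl)methyl]benzoate | CCCCCC1(Cc2c(Br)c(OCc3ccccc3)cc(OCc4ccccc4)c2C(=O)OC)OCCO1 | intermediate
8 | 4,6-bis(benzyloxy)-3-bromo-2-[(2-pentyl-1,3-dioxolan-2-yl)methyl]benzoic acid | CCCCCC1(Cc2c(Br)c(OCc3ccccc3)cc(OCc4ccccc4)c2C(=O)O)OCCO1 | intermediate
9 | tert-butyl 4,6-bis(benzyloxy)-3-bromo-2-[(2-pentyl-1,3-dioxolan-2-yl)methyl]benzoate | CCCCCC1(Cc2c(Br)c(OCc3ccccc3)cc(OCc4ccccc4)c2C(=O)OC(C)(C)C)OCCO1 | intermediate
10 | tert-butyl 4,6-bis(benzyloxy)-3-hydroxy-2-[(2-pentyl-1,3-dioxolan-2-yl)methyl]benzoate | CCCCCC1(Cc2c(O)c(OCc3ccccc3)cc(OCc4ccccc4)c2C(=O)OC(C)(C)C)OCCO1 | intermediate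
11 | 2,6-dibromo-4-methoxyphenol | COc1cc(Br)c(O)c(Br)c1 | starting material
12 | 1,3-dibromo-5-methoxy-2-(prop-2-en-1-yloxy)benzene | C=CCOc1c(Br)cc(OC)cc1Br | intermediate
13 | tert-butyl 4,6-bis(benzyloxy)-3-[3-bromo-5-methoxy-2-(prop-2-en-1-yloxy)phenoxy]-2-[(2-pentyl-1,3-dioxolan-2-yl)methyl]benzoate | C=CCOc1c(Br)cc(OC)cc1Oc2c(CC3(CCCCC)OCCO3)c(C(=O)OC(C)(C)C)c(OCc4ccccc4)cc2OCc5ccccc5 | intermediate
14 | tert-butyl 4,6-bis(benzyloxy)-3-(3-bromo-2-hydroxy-5-methoxyphenoxy)-2-[(2-pentyl-1,3-dioxolan-2-yl)methyl]benzoate | COc1cc(Br)c(O)c(Oc2c(CC3(CCCCC)OCCO3)c(C(=O)OC(C)(C)C)c(OCc4ccccc4)cc2OCc5ccccc5)c1 | intermediate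
15 | tert-butyl 4,6-bis(benzyloxy)-3-{3-bromo-5-methoxy-2-[(trimethylsilyl)oxy]phenoxy}-2-[(2-pentyl-1,3-dioxolan-2-yl)methyl]benzoate | COc1cc(Br)c(O[Si](C)(C)C)c(Oc2c(CC3(CCCCC)OCCO3)c(C(=O)OC(C)(C)C)c(OCc4ccccc4)cc2OCc5ccccc5)c1 | intermediate
16 | lithium 2-{4,6-bis(benzyloxy)-3-(tert-butoxycarbonyl)-2-[(2-pentyl-1,3-dioxolan-2-yl)methyl]phenoxy}-4-methoxy-6-(trimethylsilyl)phenolate | COc1cc([Si](C)(C)C)c([O-])c(Oc2c(CC3(CCCCC)OCCO3)c(C(=O)OC(C)(C)C)c(OCc4ccccc4)cc2OCc5ccccc5)c1.[Li+] | intermediate
17 | tert-butyl 4,6-bis(benzyloxy)-3-{5-methoxy-2-[(trifluoromethylsulfonyl)oxy]-3-(trimethylsilyl)phenoxy}-2-[(2-pentyl-1,3-dioxolan-2-yl)methyl]benzoate | COc1cc(Oc2c(CC3(CCCCC)OCCO3)c(C(=O)OC(C)(C)C)c(OCc4ccccc4)cc2OCc5ccccc5)c(OS(=O)(=O)C(F)(F)F)c([Si](C)(C)C)c1 | intermediate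
18 | dimethyl malonate | COC(=O)CC(=O)OC | starting material
19 | tert-butyl 4,6-bis(benzyloxy)-3-[(2,3-didehydro-5-methoxyphenyl)oxy]-2-[(2-pentyl-1,3-dioxolan-2-yl)methyl]benzoate (3-aryloxy-5-methoxybenzyne) | COC1=CC#CC(Oc2c(CC3(CCCCC)OCCO3)c(C(=O)OC(C)(C)C)c(OCc4ccccc4)cc2OCc5ccccc5)=C1 | intermediate
20 | tert-butyl 4,6-bis(benzyloxy)-3-[5-methoxy-2-(methoxycarbonyl)-3-(2-methoxy-2-oxoethyl)phenoxy]-2-[(2-pentyl-1,3-dioxolan-2-yl)methyl]benzoate | COC(=O)Cc1cc(OC)cc(Oc2c(CC3(CCCCC)OCCO3)c(C(=O)OC(C)(C)C)c(OCc4ccccc4)cc2OCc5ccccc5)c1C(=O)OC | intermediate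
21 | 2-{4,6-bis(benzyloxy)-3-(tert-butoxycarbonyl)-2-[(2-pentyl-1,3-dioxolan-2-yl)methyl]phenoxy}-6-(carboxymethyl)-4-methoxybenzoic acid | OC(=O)Cc1cc(OC)cc(Oc2c(CC3(CCCCC)OCCO3)c(C(=O)OC(C)(C)C)c(OCc4ccccc4)cc2OCc5ccccc5)c1C(=O)O | intermediate
22 | tert-butyl 4,6-bis(benzyloxy)-3-[(6-methoxy-1,3-dioxo-3,4-dihydro-1H-isochromen-8-yl)oxy]-2-[(2-pentyl-1,3-dioxolan-2-yl)methyl]benzoate | COc1cc2c(c(Oc3c(CC4(CCCCC)OCCO4)c(C(=O)OC(C)(C)C)c(OCc5ccccc5)cc3OCc6ccccc6)c1)C(=O)OC(=O)C2 | intermediate
23 | tert-butyl 4,6-bis(benzyloxy)-3-[(4-hexanoyl-6-methoxy-1,3-dioxo-3,4-dihydro-1H-isochromen-8-yl)oxy]-2-[(2-pentyl-1,3-dioxolan-2-yl)methyl]benzoate (racemic, enolisable) | CCCCCC(=O)C1C(=O)OC(=O)c2c(Oc3c(CC4(CCCCC)OCCO4)c(C(=O)OC(C)(C)C)c(OCc5ccccc5)cc3OCc6ccccc6)cc(OC)cc21 | intermediate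
24 | 2-(3-{4,6-bis(benzyloxy)-3-(tert-butoxycarbonyl)-2-[(2-pentyl-1,3-dioxolan-2-yl)methyl]phenoxy}-2-carboxy-5-methoxyphenyl)-3-oxooctanoic acid (racemic, enolisable) | CCCCCC(=O)C(C(=O)O)c1cc(OC)cc(Oc2c(CC3(CCCCC)OCCO3)c(C(=O)OC(C)(C)C)c(OCc4ccccc4)cc2OCc5ccccc5)c1C(=O)O | intermediate
25 | 2-{4,6-bis(benzyloxy)-3-(tert-butoxycarbonyl)-2-[(2-pentyl-1,3-dioxolan-2-yl)methyl]phenoxy}-4-methoxy-6-(2-oxoheptyl)benzoic acid | CCCCCC(=O)Cc1cc(OC)cc(Oc2c(CC3(CCCCC)OCCO3)c(C(=O)OC(C)(C)C)c(OCc4ccccc4)cc2OCc5ccccc5)c1C(=O)O | intermediate
26 | tert-butyl 4,6-bis(benzyloxy)-3-[(6-methoxy-1-oxo-3-pentyl-1H-isochromen-8-yl)oxy]-2-[(2-pentyl-1,3-dioxolan-2-yl)methyl]benzoate | CCCCCc1cc2cc(OC)cc(Oc3c(CC4(CCCCC)OCCO4)c(C(=O)OC(C)(C)C)c(OCc5ccccc5)cc3OCc6ccccc6)c2c(=O)o1 | intermediate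
27 | β-collatolic acid, 2,4-dihydroxy-5-[(6-methoxy-1-oxo-3-pentyl-1H-isochromen-8-yl)oxy]-6-(2-oxoheptyl)benzoic acid | CCCCCC(=O)Cc1c(Oc2cc(OC)cc3cc(CCCCC)oc(=O)c23)c(O)cc(O)c1C(=O)O | target

## Step count and least certain steps

Total step count: 18. Longest linear sequence: 16 steps (steps 1, 2, 4–8 and 10–18, from 1); steps 3 and 9 are side branches.

Step 13 (key step). The aryl anion may be protonated by 18 before it reaches the ester carbonyl, giving plain arylation without insertion; the acidic CH2 group of the product may be arylated by a second aryne; and the 6-methoxy group may erode regiocontrol. Fallback without an aryne, setting out from 14 and returning at 20: triflation of 14 (Tf2O, pyridine) should give the bromo triflate F1. Palladium-catalysed coupling of its C–Br bond with the Reformatsky reagent BrZnCH2CO2Me (Pd2(dba)3, P(t-Bu)3, THF), a catalyst that prefers bromide over triflate, should give the arylacetate triflate F2. Methoxycarbonylation of the triflate (CO, MeOH, Pd(OAc)2, 1,3-bis(diphenylphosphino)propane, Et3N, DMF) should then give 20.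

Step 10. C–O bond formation between two electron-rich, ortho-crowded partners may be slow, so that reduction of the bromide or double substitution of 12 takes over. Fallback by nucleophilic aromatic substitution and Baeyer–Villiger oxidation, setting out from 10 and returning at 14 (12 and 13 are bypassed): 10 and the building block 2-bromo-6-fluoro-4-methoxybenzaldehyde F3 (K2CO3, DMF, 100 °C) should give the diaryl ether aldehyde F4 by displacement of the fluoride activated by the ortho formyl group. mCPBA should convert this electron-rich aldehyde into the aryl formate F5, and methanolysis (K2CO3, MeOH) should give 14.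

Step 12. Butyllithium may attack ring B (ester addition or ring metalation) in competition with bromine–lithium exchange, or the aryllithium may be protonated before silicon migrates. Fallback that puts silicon in place before the rings are joined, setting out from 11 and 10 and returning at 17: the same silylation, exchange and migration on 11, quenched with water, should give 2-bromo-4-methoxy-6-(trimethylsilyl)phenol F6. Allylation (allyl bromide, K2CO3) gives the allyl ether F7, copper coupling with 10 under the conditions of step 10 the silylated diaryl ether F8, and deallylation (Pd(PPh3)4, morpholine) the silylphenol F9. Triflation (Tf2O, pyridine) then gives 17.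

Step 16. O-acylation, loss of the hexanoyl group by retro-Claisen cleavage during hydrolysis, or rearrangement to an isocoumarin-4-carboxylic acid that resists decarboxylation may occur. Fallback by acylation at the diester stage, setting out from 20 and returning at 25: deprotonation of 20 (LiN(SiMe3)2, two equivalents, THF, −78 °C) and C-acylation with 4 should give the β-keto ester F10. Krapcho dealkoxycarbonylation (LiCl, wet DMSO, 130 °C) should give the keto methyl ester F11, and saponification (KOH, EtOH/H2O, then acid) should give 25.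

Step 18. The liberated ring B keto acid may cyclise and dehydrate under the Lewis acid, the dihydroxybenzoic acid may decarboxylate, or deprotection may be incomplete. Fallback without Lewis acid, setting out from 26 and returning at 27: hydrogenolysis (H2, Pd/C, EtOAc, rt, stopped as soon as the benzyl groups are gone to spare the C3=C4 bond) should give the dihydroxy tert-butyl ester F12. Aqueous trifluoroacetic acid (CH2Cl2, 0 °C → rt) then removes the tert-butyl ester and the ketal to give 27.

## Further compounds

F1 | step 13 | tert-butyl 4,6-bis(benzyloxy)-3-{3-bromo-5-methoxy-2-[(trifluoromethylsulfonyl)oxy]phenoxy}-2-[(2-pentyl-1,3-dioxolan-2-yl)methyl]benzoate | COc1cc(Br)c(OS(=O)(=O)C(F)(F)F)c(Oc2c(CC3(CCCCC)OCCO3)c(C(=O)OC(C)(C)C)c(OCc4ccccc4)cc2OCc5ccccc5)c1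
F2 | step 13 | tert-butyl 4,6-bis(benzyloxy)-3-{5-methoxy-3-(2-methoxy-2-oxoethyl)-2-[(trifluoromethylsulfonyl)oxy]phenoxy}-2-[(2-pentyl-1,3-dioxolan-2-yl)methyl]benzoate | COC(=O)Cc1cc(OC)cc(Oc2c(CC3(CCCCC)OCCO3)c(C(=O)OC(C)(C)C)c(OCc4ccccc4)cc2OCc5ccccc5)c1OS(=O)(=O)C(F)(F)F
F3 | step 10 | 2-bromo-6-fluoro-4-methoxybenzaldehyde | COc1cc(F)c(C=O)c(Br)c1
F4 | step 10 | tert-butyl 4,6-bis(benzyloxy)-3-(3-bromo-2-formyl-5-methoxyphenoxy)-2-[(2-pentyl-1,3-dioxolan-2-yl)methyl]benzoate | COc1cc(Br)c(C=O)c(Oc2c(CC3(CCCCC)OCCO3)c(C(=O)OC(C)(C)C)c(OCc4ccccc4)cc2OCc5ccccc5)c1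
F5 | step 10 | tert-butyl 4,6-bis(benzyloxy)-3-[3-bromo-2-(formyloxy)-5-methoxyphenoxy]-2-[(2-pentyl-1,3-dioxolan-2-yl)methyl]benzoate | COc1cc(Br)c(OC=O)c(Oc2c(CC3(CCCCC)OCCO3)c(C(=O)OC(C)(C)C)c(OCc4ccccc4)cc2OCc5ccccc5)c1
F6 | step 12 | 2-bromo-4-methoxy-6-(trimethylsilyl)phenol | COc1cc(Br)c(O)c([Si](C)(C)C)c1
F7 | step 12 | [3-bromo-5-methoxy-2-(prop-2-en-1-yloxy)phenyl]trimethylsilane | C=CCOc1c(Br)cc(OC)cc1[Si](C)(C)C
F8 | step 12 | tert-butyl 4,6-bis(benzyloxy)-3-[5-methoxy-2-(prop-2-en-1-yloxy)-3-(trimethylsilyl)phenoxy]-2-[(2-pentyl-1,3-dioxolan-2-yl)methyl]benzoate | C=CCOc1c([Si](C)(C)C)cc(OC)cc1Oc2c(CC3(CCCCC)OCCO3)c(C(=O)OC(C)(C)C)c(OCc4ccccc4)cc2OCc5ccccc5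
F9 | step 12 | tert-butyl 4,6-bis(benzyloxy)-3-[2-hydroxy-5-methoxy-3-(trimethylsilyl)phenoxy]-2-[(2-pentyl-1,3-dioxolan-2-yl)methyl]benzoate | COc1cc([Si](C)(C)C)c(O)c(Oc2c(CC3(CCCCC)OCCO3)c(C(=O)OC(C)(C)C)c(OCc4ccccc4)cc2OCc5ccccc5)c1
F10 | step 16 | methyl 2-(3-{4,6-bis(benzyloxy)-3-(tert-butoxycarbonyl)-2-[(2-pentyl-1,3-dioxolan-2-yl)methyl]phenoxy}-5-methoxy-2-(methoxycarbonyl)phenyl)-3-oxooctanoate (racemic, enolisable) | CCCCCC(=O)C(C(=O)OC)c1cc(OC)cc(Oc2c(CC3(CCCCC)OCCO3)c(C(=O)OC(C)(C)C)c(OCc4ccccc4)cc2OCc5ccccc5)c1C(=O)OC
F11 | step 16 | tert-butyl 4,6-bis(benzyloxy)-3-[5-methoxy-2-(methoxycarbonyl)-3-(2-oxoheptyl)phenoxy]-2-[(2-pentyl-1,3-dioxolan-2-yl)methyl]benzoate | CCCCCC(=O)Cc1cc(OC)cc(Oc2c(CC3(CCCCC)OCCO3)c(C(=O)OC(C)(C)C)c(OCc4ccccc4)cc2OCc5ccccc5)c1C(=O)OC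
F12 | step 18 | tert-butyl 2,4-dihydroxy-5-[(6-methoxy-1-oxo-3-pentyl-1H-isochromen-8-yl)oxy]-6-[(2-pentyl-1,3-dioxolan-2-yl)methyl]benzoate | CCCCCc1cc2cc(OC)cc(Oc3c(CC4(CCCCC)OCCO4)c(C(=O)OC(C)(C)C)c(O)cc3O)c2c(=O)o1
A1 | alternative 1 | methyl 4-hydroxy-2-oxo-6-[(2-pentyl-1,3-dioxolan-2-yl)methyl]cyclohex-3-ene-1-carboxylate (racemic, trans drawn, configuration immaterial) | COC(=O)[C@@H]1[C@@H](CC2(CCCCC)OCCO2)CC(O)=CC1=O
A2 | alternative 1 | (E)-5-(2-pentyl-1,3-dioxolan-2-yl)pent-3-en-2-one | CC(=O)/C=C/CC1(CCCCC)OCCO1
A3 | alternative 2 | 4-[(6-methoxy-1-oxo-3-pentyl-1H-isochromen-8-yl)oxy]-5,7-diisopropoxy-2-pentylindan-1-one (racemic) | CCCCCC1Cc2c(Oc3cc(OC)cc4cc(CCCCC)oc(=O)c34)c(OC(C)C)cc(OC(C)C)c2C1=O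
A4 | alternative 2 | 2-methylideneheptanoyl chloride | C=C(CCCCC)C(=O)Cl
A5 | alternative 2 | 8-(2,4-diisopropoxyphenoxy)-6-methoxy-3-pentyl-1H-isochromen-1-one | CCCCCc1cc2cc(OC)cc(Oc3ccc(OC(C)C)cc3OC(C)C)c2c(=O)o1
A6 | alternative 3 | benzyl 2,4-dihydroxy-5-[(6-methoxy-1-oxo-3-pentyl-1H-isochromen-8-yl)oxy]-6-[(2-pentyl-1,3-dioxolan-2-yl)methyl]benzoate | CCCCCC1(Cc2c(C(=O)OCc3ccccc3)c(O)cc(O)c2Oc2cc(OC)cc3cc(CCCCC)oc(=O)c23)OCCO1
A7 | alternative 3 | 6-methoxy-8-{[4-methoxy-2,4-bis(trimethylsilyloxy)buta-1,3-dien-1-yl]oxy}-3-pentyl-1H-isochromen-1-one (double-bond geometry not specified) | COC(O[Si](C)(C)C)=CC(O[Si](C)(C)C)=COc1cc(OC)cc2cc(CCCCC)oc(=O)c12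
A8 | alternative 3 | benzyl 4-(2-pentyl-1,3-dioxolan-2-yl)but-2-ynoate | CCCCCC1(CC#CC(=O)OCc2ccccc2)OCCO1
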